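Ring positions are numbered as in the target throughout, also in open-chain intermediates: C1 (methyl-bearing alkene carbon), C2, C3, C4 (isopropyl), C5 (ester carbinol), C6, C7 (tertiary carbinol), C8–C10. Compound numbers are those of the steps and of the compound list.

## Analysis of the target

- The target 27 is a germacrane-type sesquiterpenoid ester on a single ten-membered carbocycle.
- C1=C2–C3=C4 is a conjugated diene with both double bonds trisubstituted. The ring passes trans through C1=C2 (E) and cis through C3=C4 (Z), so the core is a strained E,Z-cyclodeca-1,3-diene whose only hydrogen-bearing sp2 carbons are C2 and C3.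
- There are two stereocentres, C5 (S) and C7 (S). They are 1,3-related, with both oxygen atoms on the same side of the extended C4–C8 chain. No third stereocentre links them, so neither can be relied on to control the other across a flexible medium ring.
- The C5–O bond is the most sensitive element: it is allylic to a diene and would ionise to a pentadienyl cation with acid or Lewis acid. The tertiary C7 alcohol (elimination), the diene (oxidation, acid-triggered transannular cyclisation), the free phenol and the ester (cleavage or migration under strong base) also need care.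
- The difficulty is the combination of a medium ring, two defined trisubstituted alkene geometries and an oxygen at the most labile ring position.
- The plan rests on the C5 methylene of the deoxygenated ring 20. It is one of four allylic C–H sites (C5, C10, the C1 methyl, the isopropyl methine) and the one that lies 1,3 to the C7 hydroxyl. Only a protein pocket can be expected to single it out and to choose one of its two hydrogens.

## Retrosynthetic reasoning

**Ester and phenol (27 ⇒ 26 ⇒ 22 + 25; 25 ⇒ 24 ⇒ 23).** The last bonds made are the phenol O–H and the acyl C–O bond at the C5 oxygen. Cutting on the acyl side makes the forward reaction an acylation at oxygen, which cannot disturb the C5 stereocentre or ionise the dienylic C–O bond. The forward step must distinguish the secondary C5 hydroxyl of 22 from the tertiary C7 hydroxyl, which sterics should do. The phenol of 23 is masked as the silyl ether in 25 so that the activated acid does not acylate itself; it leaves with fluoride at 0 °C, without acid.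

**C5–O bond (22 ⇒ 20 + 21).** Removing the C5 oxygen is the central simplification. Compound 20 has one stereocentre instead of two, no ionisable allylic C–O bond and no protecting-group problem, so the strained diene ring can be built with robust organometallic chemistry. The price is that the forward reaction must pick C5 out of four allylic positions and replace its pro-S hydrogen without epoxidising the diene. No chemical oxidant does that, so the step is assigned to an engineered P450 monooxygenase using 21.

**O–Si bond (20 ⇒ 19).** The free C7 hydroxyl is wanted only at the enzymatic step, where it serves as the polar handle. Before that it is carried as a silyl ether, because the chain is assembled with Grignard, copper and aluminium reagents.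

**Ring bond C2–C3 (19 ⇒ 18).** The ring is opened at the single bond in the middle of the diene. C2 and C3 are the least hindered coupling sites, and each half then carries one complete, configurationally defined trisubstituted alkene. A cut at an sp3–sp3 bond (C8–C9, C9–C10) has no functional group in 20 to support it, and metathesis through either double bond could not control E against Z in a ten-membered ring. The forward step must keep both geometries and beat oligomerisation.

**C1–CH3 and C2–B bonds (18 ⇒ 15 + 16, through 17).** The E-alkenylboronate is traced to a terminal alkyne. Syn addition of methyl and metal from 16 fixes methyl on C1 and the metal on C2, cis to each other, which is the C1=C2 geometry of the target. Boron is chosen as the final metal because 18 can be isolated and purified before the ring closure.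

**C10–C1 bond and the prenyl end (15 ⇒ 14 ⇒ 13 ⇒ 10, through 11 and 12).** The alkyne carbons C1 and C2 are attached by alkylation at C10. C10 is the alkene CH of the isopropylidene end of 10, set free by oxidative cleavage and reduced. The forward steps must cleave the electron-rich alkene in the presence of the alkenyl iodide and substitute only the sp3 iodide of 14.

**C4–C5 and C3–I bonds (10 ⇒ 5 + 6, through 7, 8 and 9).** The trisubstituted iodoalkene is cut between C4 and C5. Syn addition of the C5 alkylcopper to the alkyne 6 puts the chain on C4 and copper on C3, cis to C5, so iodine, and later C2, ends up cis to C5. The reverse pairing (isopropyl metal added to a chain alkyne) would give the wrong geometry.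

**Functional-group changes and chiral pool (5 ⇒ 4 ⇒ 2 ⇒ 1, through 3).** The bromide comes from anti-Markovnikov hydration of the vinyl group of silylated linalool. Compound 1 supplies C5–C10, the C7 methyl and the C7 stereocentre with the correct configuration, so this centre is never created or touched in the route.

## Alternatives that were turned down

**Alternative 1: fragmentation of a five–seven bicycle.**
- Disconnection: a transannular C1–C7 bond is added retrosynthetically, so the ten-membered dienone A1 derives from a fused bicycle.
- Forward key step: a tertiary alkoxide at C7 pushes out a sulfonate at C2 while the C1–C7 bond breaks anti-periplanar to it, giving C1=C2 and the C7 carbonyl.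
- For it: the medium ring is never closed end to end; the C1=C2 geometry follows stereospecifically from the relative configuration at C1 and C2; the C5 oxygen is carried from the start. Every step is a known reaction type, so on certainty of the individual reactions it is stronger than the chosen route.
- Against it:
  - The leaving group at C2 is allylic to C3=C4, so ionisation and allylic substitution compete with the concerted fragmentation.
  - The base that triggers the step meets, in A1, a ketone whose β-carbon C5 carries an ether. Enolisation toward C6 and loss of the C5 alkoxide would erase the C5 stereocentre.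
  - The bicyclic precursor needs four correctly related stereocentres (C1, C2, C5, C7), three of which serve only the fragmentation.
  - C7 must afterwards receive its methyl group from the correct face of a flexible ten-membered ketone, with no reliable control element.
  - Oxidative removal of the 4-methoxybenzyl ether next to an electron-rich diene is awkward.
- Comparison: the chosen route takes C7 ready-made from 1, keeps the ring precursor 20 free of labile groups and is clearly shorter. What it gives up is the certainty that every step has precedent.

**Alternative 2: methylalumination and ring closure at C2–C3 with the C5 oxygen in place.**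
- Disconnection: the C2–C3 and C1–CH3 bonds, with C5 already carrying a silyl ether.
- Forward key step: zirconium-catalysed addition of 16 to a terminal alkyne, then palladium-catalysed intramolecular coupling with the tethered iodoalkene, giving A2.
- For it: the ring-closing logic is the one used here for 19; both alkene geometries come from carbometalations; C5 is fixed early by a reagent-controlled ketone reduction, so there is no selectivity problem among allylic C–H bonds. On certainty it is the stronger plan, and it is kept as the fallback for step 11.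
- Against it:
  - The C5 stereocentre costs about seven extra operations before the ring closure (oxidation, alkynylation, oxidation, asymmetric reduction, desilylation, directed carbomagnesiation, protection).
  - The coupling must then take place with a bulky silyloxy group next to C4, adding allylic strain to an already strained closure.
  - The dienylic C5–O bond has to survive Lewis-acidic aluminium species.
- Comparison: the chosen route reaches 22 in four fewer steps and builds the ring on a substrate without the labile oxygen. The same dienol 20 could also serve for other hydroxylated congeners. Alternative 2 offers certainty in exchange.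

**Alternative 3: conrotatory cyclobutene opening.**
- Disconnection: the diene itself. The C2–C3 single bond and both double bonds derive from a cyclobutene whose C1–C4 bond fuses it cis to an eight-membered ketone.
- Forward key step: thermal 4π ring opening, giving the dienone A3.
- For it: orbital symmetry guarantees that a cis-fused cyclobutene gives one E and one Z double bond; the ring arises by two-carbon expansion without high dilution or metals; the C5 ketone is a handle for the carbinol. For the construction of the diene ring it is the more elegant plan and in that respect stronger.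
- Against it:
  - Conrotation can run in two senses, giving either the (1E,3Z) or the (1Z,3E) diene. Only the preference of the C5 acyl carbon for inward and of isopropyl for outward rotation at the same quaternary carbon would decide.
  - The precursor has two adjacent quaternary fusion carbons on an eight-membered ring that also carries the remote C7 stereocentre, and is hard to make.
  - The cross-conjugated dienone can undergo further thermal hydrogen shifts.
  - The C5 ketone must finally be reduced to the S carbinol in a flexible ring under substrate control alone.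
- Comparison: both plans create the C5 stereocentre last. The chosen one hands site and face to a catalyst that can be evolved, and reaches its ring precursor from 1 by ten linear steps of standard chemistry.

Key step: step 11

Remark on descriptors: in 19 and 20 the C3=C4 bond is E by the sequence rules, because isopropyl outranks the C5 methylene. Its geometry is that of the Z bond of 22, 26 and 27, where oxygenated C5 outranks isopropyl.
Assumption 1: compound 1 is used in high enantiomeric purity (enriched if the commercial lot requires it).
Assumption 2: a CYP102A1 variant with the required selectivity is found by screening and directed evolution against 20 before step 11 is run preparatively.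

## Route

Step 1
Reactants: 1 (S)-(+)-linalool
Product: 2 triethyl{[(3S)-3,7-dimethylocta-1,6-dien-3-yl]oxy}silane
Conditions: Et3SiOTf, 2,6-lutidine, CH2Cl2, −78 to 0 °C
Reagents that add atoms: triethylsilyl trifluoromethanesulfonate, CC[Si](CC)(CC)OS(=O)(=O)C(F)(F)F
Why: Silylation of a tertiary allylic alcohol with a silyl triflate and a hindered pyridine base is standard; it removes the only acidic proton before the organometallic steps and does not touch the C7 stereocentre.

Step 2
Reactants: 2 triethyl{[(3S)-3,7-dimethylocta-1,6-dien-3-yl]oxy}silane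
Product: 4 (3S)-3,7-dimethyl-3-(triethylsilyloxy)oct-6-en-1-ol, via B-alkyl-9-borabicyclo[3.3.1]nonane 3 (not isolated)
Conditions: 9-BBN, THF, 0 °C to rt; then NaOH, H2O2, 0 °C to rt
Reagents that add atoms: hydrogen peroxide, OO
Why: Hydroboration–oxidation; the bulky dialkylborane adds only to the monosubstituted vinyl group, with boron on the terminal carbon (the later C5), and leaves the trisubstituted alkene alone; alkaline peroxide replaces boron by hydroxyl and no stereocentre is formed.

Step 3
Reactants: 4 (3S)-3,7-dimethyl-3-(triethylsilyloxy)oct-6-en-1-ol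
Product: 5 {[(3S)-1-bromo-3,7-dimethyloct-6-en-3-yl]oxy}triethylsilane
Conditions: CBr4, PPh3, 2,6-lutidine, CH2Cl2, 0 °C
Reagents that add atoms: carbon tetrabromide, BrC(Br)(Br)Br
Why: Appel reaction; the primary alcohol is displaced through its alkoxyphosphonium ion under nearly neutral conditions, and the lutidine buffer protects the tertiary silyl ether from traces of HBr.

Step 4
Reactants: 5 {[(3S)-1-bromo-3,7-dimethyloct-6-en-3-yl]oxy}triethylsilane; 6 3-methylbut-1-yne
Product: 10 triethyl{[(1E,5S)-1-iodo-5,9-dimethyl-2-(propan-2-yl)deca-1,8-dien-5-yl]oxy}silane, via alkylmagnesium bromide 7 (not isolated), via alkylcopper 8 (not isolated), via alkenylcopper 9 (not isolated)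
Conditions: Mg, Et2O, reflux; CuBr·SMe2, Et2O/Me2S, −45 °C; 6, −25 °C; I2, THF, −50 to 0 °C
Reagents that add atoms: iodine, II
Why: Normant carbocupration; the alkylcopper adds syn across the terminal alkyne with the alkyl group on the substituted carbon (C4) and copper on the terminal carbon (C3), so C5 and copper are cis, and iodinolysis with retention gives the iodide whose iodine, the later bond to C2, is cis to C5 as in the target. The γ-silyloxy organometallics have no β-leaving group and should be stable.

Step 5
Reactants: 10 triethyl{[(1E,5S)-1-iodo-5,9-dimethyl-2-(propan-2-yl)deca-1,8-dien-5-yl]oxy}silane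
Product: 13 (4R,7E)-8-iodo-4-methyl-7-(propan-2-yl)-4-(triethylsilyloxy)oct-7-en-1-ol, via vicinal diol 11 (not isolated), via aldehyde 12 (not isolated)
Conditions: OsO4 (cat.), NaIO4, 2,6-lutidine, dioxane/H2O, rt; then NaBH4, MeOH, 0 °C
Reagents that add atoms: osmium tetroxide, O=[Os](=O)(=O)=O; sodium periodate, [Na+].[O-]I(=O)(=O)=O
Why: Lemieux–Johnson cleavage followed by borohydride reduction; OsO4 selects the electron-rich dialkyl-substituted alkene over the iodine-bearing, more hindered one, periodate cleaves the diol with loss of acetone, and the crude aldehyde is reduced to the C10 alcohol. The descriptor at C7 changes to R only because the priorities change.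

Step 6
Reactants: 13 (4R,7E)-8-iodo-4-methyl-7-(propan-2-yl)-4-(triethylsilyloxy)oct-7-en-1-ol
Product: 14 triethyl{[(1E,5R)-1,8-diiodo-5-methyl-2-(propan-2-yl)oct-1-en-5-yl]oxy}silane
Conditions: I2, PPh3, imidazole, CH2Cl2, 0 °C to rt
Reagents that add atoms: iodine, II
Why: Appel-type iodination of the primary alcohol by SN2 displacement of its alkoxyphosphonium ion; the alkenyl iodide and the silyl ether are inert under these conditions.

Step 7
Reactants: 14 triethyl{[(1E,5R)-1,8-diiodo-5-methyl-2-(propan-2-yl)oct-1-en-5-yl]oxy}silane
Product: 15 triethyl{[(1E,5S)-1-iodo-5-methyl-2-(propan-2-yl)dec-1-en-9-yn-5-yl]oxy}silane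
Conditions: LiC≡CH·H2NCH2CH2NH2, DMSO, 15 °C to rt
Reagents that add atoms: lithium acetylide–ethylenediamine complex, [Li]C#C.NCCN
Why: SN2 alkylation of an acetylide at the primary iodide in a dipolar aprotic solvent installs C1 and C2; the sp2 carbon–iodine bond cannot undergo SN2 and its neighbouring carbon bears no hydrogen, so the alkenyl iodide should survive.

Step 8
Reactants: 15 triethyl{[(1E,5S)-1-iodo-5-methyl-2-(propan-2-yl)dec-1-en-9-yn-5-yl]oxy}silane; 16 trimethylaluminium
Product: 18 triethyl{[(1E,5S,9E)-1-iodo-5,9-dimethyl-2-(propan-2-yl)-10-(4,4,5,5-tetramethyl-1,3,2-dioxaborolan-2-yl)deca-1,9-dien-5-yl]oxy}silane, via alkenyldimethylalane 17 (not isolated)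
Conditions: Me3Al, Cp2ZrCl2 (0.5 equiv), CH2Cl2, 0 °C to rt; then i-PrOBpin, THF, 0 °C to rt
Reagents that add atoms: 2-isopropoxy-4,4,5,5-tetramethyl-1,3,2-dioxaborolane, CC(C)OB1OC(C)(C)C(C)(C)O1
Why: Negishi zirconium-catalysed carboalumination followed by aluminium-to-boron exchange; methyl and aluminium add syn with methyl on the internal carbon (C1), so the metal on C2 is cis to the new methyl and trans to C10, and the borate ester takes over the alkenyl group with retention to give an isolable E-alkenylboronate.

Step 9
Reactants: 18 triethyl{[(1E,5S,9E)-1-iodo-5,9-dimethyl-2-(propan-2-yl)-10-(4,4,5,5-tetramethyl-1,3,2-dioxaborolan-2-yl)deca-1,9-dien-5-yl]oxy}silane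
Product: 19 triethyl{[(1E,3E,7S)-4-isopropyl-1,7-dimethylcyclodeca-1,3-dien-7-yl]oxy}silane
Conditions: Pd(PPh3)4 (20 mol %), TlOEt, THF/H2O, rt, slow addition to 0.001 M
Reagents that add atoms: none
Why: Intramolecular Suzuki–Miyaura coupling under high dilution; zerovalent palladium inserts into the C3–iodine bond, the base-activated boronate transfers C2, and reductive elimination from an eleven-membered palladacycle forms the C2–C3 bond with retention at both alkenes. The two carbons joined are the least hindered sp2 positions of the diene, which keeps the closure as easy as the ring allows.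

Step 10
Reactants: 19 triethyl{[(1E,3E,7S)-4-isopropyl-1,7-dimethylcyclodeca-1,3-dien-7-yl]oxy}silane
Product: 20 (1E,3E,7S)-4-isopropyl-1,7-dimethylcyclodeca-1,3-dien-7-ol
Conditions: Bu4NF, THF, rt to 45 °C
Reagents that add atoms: none
Why: Fluoride cleavage of the tertiary silyl ether; nothing else in this hydrocarbon diene responds to fluoride, and the free C7 hydroxyl is needed as the polar handle for the enzyme.

Step 11
Reactants: 20 (1E,3E,7S)-4-isopropyl-1,7-dimethylcyclodeca-1,3-dien-7-ol; 21 dioxygen
Product: 22 (1E,3Z,5S,7S)-4-isopropyl-1,7-dimethylcyclodeca-1,3-diene-5,7-diol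
Conditions: CYP102A1 (P450 BM3) variant from directed evolution (E. coli lysate), air, NADP+ (cat.), D-glucose, glucose dehydrogenase, KPi buffer pH 8.0, 2% DMSO, 25 °C
Reagents that add atoms: none
Why: Proposed new method: no enzyme variant is yet known for this dienol, so the step rests on the general mechanism of P450 hydroxylation, in which the ferryl-oxo porphyrin radical cation abstracts a hydrogen atom and the carbon radical recombines with the iron-bound hydroxyl on the same face, and on the closest known reaction type, the regio- and enantioselective allylic hydroxylation of terpenes and macrocyclic terpene alcohols by evolved CYP102A1 variants. Here the pro-S hydrogen at C5 would be removed and replaced with retention, which gives the 5S carbinol and turns the C3=C4 descriptor into Z without moving the alkene. No ring is closed. The new stereocentre is under catalyst control: the protein pocket fixes which face of C5 is presented to the iron, and the C7 hydroxyl is expected to hydrogen-bond to a polar residue placed in the pocket so that the 1,3-related C5 lies over the haem. The step needs site selectivity over C10, the C1 methyl and the isopropyl methine, chemoselectivity over epoxidation of the diene and over further oxidation to the dienone, and rebound at C5 rather than at C3 or C1 of the delocalised radical. The substrate contributes the weak dienylic C5–H bond and the anchoring hydroxyl; the rest has to come from screening and directed evolution. The diol is more polar than the substrate and should leave the pocket, which limits over-oxidation.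

Step 12
Reactants: 23 4-hydroxybenzoic acid
Product: 25 4-(tert-butyldimethylsilyloxy)benzoic acid, via silyl ester 24 (not isolated)
Conditions: t-BuMe2SiCl, imidazole, DMF, rt; then AcOH/THF/H2O, rt
Reagents that add atoms: tert-butyldimethylsilyl chloride, CC(C)(C)[Si](C)(C)Cl
Why: Exhaustive silylation of phenol and acid followed by selective hydrolysis of the far more labile silyl ester leaves the aryl silyl ether, which blocks self-acylation of the hydroxy acid in step 13.

Step 13
Reactants: 22 (1E,3Z,5S,7S)-4-isopropyl-1,7-dimethylcyclodeca-1,3-diene-5,7-diol; 25 4-(tert-butyldimethylsilyloxy)benzoic acid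
Product: 26 (1E,3Z,5S,7S)-7-hydroxy-4-isopropyl-1,7-dimethylcyclodeca-1,3-dien-5-yl 4-(tert-butyldimethylsilyloxy)benzoate
Conditions: EDC·HCl, DMAP, CH2Cl2, 0 °C to rt
Reagents that add atoms: none
Why: Steglich esterification; the acylpyridinium ion acylates the secondary C5 hydroxyl while the tertiary C7 hydroxyl is too hindered to react. The medium is free of acid, so the dienylic C5–O bond should not ionise, and the C5 configuration is kept because only the O–H bond is broken.

Step 14
Reactants: 26 (1E,3Z,5S,7S)-7-hydroxy-4-isopropyl-1,7-dimethylcyclodeca-1,3-dien-5-yl 4-(tert-butyldimethylsilyloxy)benzoate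
Product: 27 (1E,3Z,5S,7S)-7-hydroxy-4-isopropyl-1,7-dimethylcyclodeca-1,3-dien-5-yl 4-hydroxybenzoate
Conditions: Bu4NF, AcOH, THF, 0 °C
Reagents that add atoms: none
Why: Fluoride cleaves the aryl silyl ether rapidly at 0 °C; the acetic acid buffer protonates the phenoxide at once, which should prevent ester exchange or acyl migration to C7.

## Compound list

1 | (S)-(+)-linalool, (3S)-3,7-dimethylocta-1,6-dien-3-ol | C=C[C@@](C)(O)CCC=C(C)C | starting material
2 | triethyl{[(3S)-3,7-dimethylocta-1,6-dien-3-yl]oxy}silane | C=C[C@@](C)(O[Si](CC)(CC)CC)CCC=C(C)C | intermediate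
3 | 9-[(3R)-3,7-dimethyl-3-(triethylsilyloxy)oct-6-en-1-yl]-9-borabicyclo[3.3.1]nonane | B1(C2CCCC1CCC2)CC[C@@](C)(O[Si](CC)(CC)CC)CCC=C(C)C | intermediate
4 | (3S)-3,7-dimethyl-3-(triethylsilyloxy)oct-6-en-1-ol | OCC[C@@](C)(O[Si](CC)(CC)CC)CCC=C(C)C | intermediate
5 | {[(3S)-1-bromo-3,7-dimethyloct-6-en-3-yl]oxy}triethylsilane | BrCC[C@@](C)(O[Si](CC)(CC)CC)CCC=C(C)C | intermediate
6 | 3-methylbut-1-yne | CC(C)C#C | starting material
7 | [(3S)-3,7-dimethyl-3-(triethylsilyloxy)oct-6-en-1-yl]magnesium bromide | Br[Mg]CC[C@@](C)(O[Si](CC)(CC)CC)CCC=C(C)C | intermediate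
8 | [(3S)-3,7-dimethyl-3-(triethylsilyloxy)oct-6-en-1-yl]copper (MgBr2 complex) | [Cu]CC[C@@](C)(O[Si](CC)(CC)CC)CCC=C(C)C | intermediate
9 | [(1E,5S)-5,9-dimethyl-2-(propan-2-yl)-5-(triethylsilyloxy)deca-1,8-dien-1-yl]copper | [Cu]/C=C(/C(C)C)CC[C@@](C)(O[Si](CC)(CC)CC)CCC=C(C)C | intermediate
10 | triethyl{[(1E,5S)-1-iodo-5,9-dimethyl-2-(propan-2-yl)deca-1,8-dien-5-yl]oxy}silane | I/C=C(/C(C)C)CC[C@@](C)(O[Si](CC)(CC)CC)CCC=C(C)C | intermediate
11 | (6R,9E)-10-iodo-2,6-dimethyl-9-(propan-2-yl)-6-(triethylsilyloxy)dec-9-ene-2,3-diol, both C3 epimers | I/C=C(/C(C)C)CC[C@@](C)(O[Si](CC)(CC)CC)CCC(O)C(C)(C)O | intermediate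
12 | (4R,7E)-8-iodo-4-methyl-7-(propan-2-yl)-4-(triethylsilyloxy)oct-7-enal | I/C=C(/C(C)C)CC[C@@](C)(O[Si](CC)(CC)CC)CCC=O | intermediate
13 | (4R,7E)-8-iodo-4-methyl-7-(propan-2-yl)-4-(triethylsilyloxy)oct-7-en-1-ol | I/C=C(/C(C)C)CC[C@@](C)(O[Si](CC)(CC)CC)CCCO | intermediate
14 | triethyl{[(1E,5R)-1,8-diiodo-5-methyl-2-(propan-2-yl)oct-1-en-5-yl]oxy}silane | I/C=C(/C(C)C)CC[C@@](C)(O[Si](CC)(CC)CC)CCCI | intermediate
15 | triethyl{[(1E,5S)-1-iodo-5-methyl-2-(propan-2-yl)dec-1-en-9-yn-5-yl]oxy}silane | I/C=C(/C(C)C)CC[C@@](C)(O[Si](CC)(CC)CC)CCCC#C | intermediate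
16 | trimethylaluminium | C[Al](C)C | starting material
17 | [(1E,6S,9E)-10-iodo-2,6-dimethyl-9-(propan-2-yl)-6-(triethylsilyloxy)deca-1,9-dien-1-yl]dimethylalumane | I/C=C(/C(C)C)CC[C@@](C)(O[Si](CC)(CC)CC)CCC/C(C)=C/[Al](C)C | intermediate
18 | triethyl{[(1E,5S,9E)-1-iodo-5,9-dimethyl-2-(propan-2-yl)-10-(4,4,5,5-tetramethyl-1,3,2-dioxaborolan-2-yl)deca-1,9-dien-5-yl]oxy}silane | I/C=C(/C(C)C)CC[C@@](C)(O[Si](CC)(CC)CC)CCC/C(C)=C/B1OC(C)(C)C(C)(C)O1 | intermediate
19 | triethyl{[(1E,3E,7S)-4-isopropyl-1,7-dimethylcyclodeca-1,3-dien-7-yl]oxy}silane (target numbering) | C/C1=C\C=C(\C(C)C)CC[C@@](C)(O[Si](CC)(CC)CC)CCC1 | intermediate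
20 | (1E,3E,7S)-4-isopropyl-1,7-dimethylcyclodeca-1,3-dien-7-ol (target numbering) | C/C1=C\C=C(\C(C)C)CC[C@@](C)(O)CCC1 | intermediate
21 | dioxygen | O=O | starting material
22 | (1E,3Z,5S,7S)-4-isopropyl-1,7-dimethylcyclodeca-1,3-diene-5,7-diol (target numbering) | C/C1=C\C=C(\C(C)C)[C@@H](O)C[C@@](C)(O)CCC1 | intermediate
23 | 4-hydroxybenzoic acid | O=C(O)c1ccc(O)cc1 | starting material
24 | tert-butyldimethylsilyl 4-(tert-butyldimethylsilyloxy)benzoate | CC(C)(C)[Si](C)(C)OC(=O)c1ccc(O[Si](C)(C)C(C)(C)C)cc1 | intermediate
25 | 4-(tert-butyldimethylsilyloxy)benzoic acid | O=C(O)c1ccc(O[Si](C)(C)C(C)(C)C)cc1 | intermediate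
26 | (1E,3Z,5S,7S)-7-hydroxy-4-isopropyl-1,7-dimethylcyclodeca-1,3-dien-5-yl 4-(tert-butyldimethylsilyloxy)benzoate (target numbering) | C/C1=C\C=C(\C(C)C)[C@@H](OC(=O)c2ccc(O[Si](C)(C)C(C)(C)C)cc2)C[C@@](C)(O)CCC1 | intermediate
27 | (1E,3Z,5S,7S)-7-hydroxy-4-isopropyl-1,7-dimethylcyclodeca-1,3-dien-5-yl 4-hydroxybenzoate (target numbering), CNP0130127.1 | C/C1=C\C=C(\C(C)C)[C@@H](OC(=O)c2ccc(O)cc2)C[C@@](C)(O)CCC1 | target

## Step count and least certain steps

Total step count: 14. Longest linear sequence: 13 steps (steps 1 to 11, 13 and 14, from 1 to 27); step 12 is a one-step branch.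

**Step 11 (key step, proposed new method).**
- What may go wrong: hydroxylation at another allylic site, epoxidation of the diene, or rebound at C3 or C1 with allylic transposition, because an unevolved pocket has no reason to prefer C5; low turnover on a bulky tertiary alcohol; further oxidation of the new carbinol to the dienone.
- Fallback (known chemistry, sets out from 4, returns at 22): the C5 oxygen is put in before the ring is closed.
  - Dess–Martin oxidation of 4 would give the aldehyde (3S)-3,7-dimethyl-3-(triethylsilyloxy)oct-6-enal F1.
  - Addition of lithium trimethylsilylacetylide gives the C5-epimeric silylated propargylic alcohols F2, which are oxidised to the ynone F3.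
  - Noyori transfer hydrogenation with [RuCl(p-cymene)((S,S)-TsDPEN)] in i-PrOH fixes C5 in the silylated (S)-propargylic alcohol F4. This catalyst enantiomer is expected, by the usual sense of induction for alkynyl ketones, to give the S carbinol.
  - K2CO3 in MeOH frees the terminal propargylic alcohol F5.
  - CuI-catalysed anti-carbomagnesiation with i-PrMgCl runs through the five-membered magnesium chelate F6, which places isopropyl on C4 and magnesium on C3 cis to C5. Iodination gives the iodo allylic alcohol F7.
  - Silylation with t-BuMe2SiOTf and 2,6-lutidine gives the bis-silyl ether F8.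
  - The operations of steps 5 to 9 are then repeated: vicinal diol F9, aldehyde F10, primary alcohol F11, diiodide F12, terminal alkyne F13, alkenylalane F14, alkenylboronate F15, and ring closure to the bis-silylated cyclodecadiene F16.
  - Bu4NF removes both silyl groups and gives 22, from which steps 13 and 14 follow unchanged. The detour costs four more steps than the enzymatic route.

**Step 9 (ring closure).**
- What may go wrong: intermolecular coupling to oligomers outruns the closure because the palladacycle leading to the E,Z-diene ring is strained; protodeboronation during the slow reaction.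
- Fallback (sets out from 15, returns at 19): the boron partner is given up and two carbon–iodine termini are coupled reductively. Carboalumination of 15 as in step 8, through 17, is followed by iodinolysis instead of boron transfer, to give the (1E,9E)-diiodide F17. Ring closure is then attempted with stoichiometric zerovalent nickel (Ni(cod)2, PPh3, DMF, 50 °C, high dilution), a reductive alkenyl–alkenyl coupling that needs no base and no transmetalation step.

**Step 8 (carboalumination and boron transfer).**
- What may go wrong: transfer of methyl instead of the alkenyl group from aluminium to boron, or sluggish carboalumination because the silyl ether binds the aluminium reagent.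
- Fallback (sets out from 15, returns at 18): copper-catalysed methylboration of the terminal alkyne (CuCl, Xantphos, B2pin2, MeI, KOt-Bu, THF). The boryl-copper species adds syn with boron on the terminal carbon, and the alkenylcopper is methylated at C1, so 18 is reached directly by a different carbometalation; no new isolated compound arises.

**Step 4 (carbocupration).**
- What may go wrong: slow or regiochemically imperfect addition of the functionalised alkylcopper to the α-branched alkyne, and thermal decay of the organocopper before it adds.
- Fallback (sets out from 5 and 6, returns at 10):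
  - Syn bromoboration of 6 with BBr3 gives the (Z)-alkenyldibromoborane F18, and pinacol converts it into the bromoalkenyl boronate F19, bromine cis to boron.
  - Grignard reagent 7, made from 5, is transmetalated with ZnBr2 to the alkylzinc bromide F20.
  - Negishi coupling (Pd(t-Bu3P)2, THF) replaces bromine with retention and gives the alkenylboronate F21, in which C5 is cis to boron.
  - I2 and NaOH exchange boron for iodine with retention and deliver 10.

## Further compounds

F1 | step 11 | (3S)-3,7-dimethyl-3-(triethylsilyloxy)oct-6-enal | O=CC[C@@](C)(O[Si](CC)(CC)CC)CCC=C(C)C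
F2 | step 11 | (5S)-5,9-dimethyl-5-(triethylsilyloxy)-1-(trimethylsilyl)dec-8-en-1-yn-3-ol, both C3 epimers | C[Si](C)(C)C#CC(O)C[C@@](C)(O[Si](CC)(CC)CC)CCC=C(C)C
F3 | step 11 | (5S)-5,9-dimethyl-5-(triethylsilyloxy)-1-(trimethylsilyl)dec-8-en-1-yn-3-one | C[Si](C)(C)C#CC(=O)C[C@@](C)(O[Si](CC)(CC)CC)CCC=C(C)C
F4 | step 11 | (3S,5S)-5,9-dimethyl-5-(triethylsilyloxy)-1-(trimethylsilyl)dec-8-en-1-yn-3-ol | C[Si](C)(C)C#C[C@@H](O)C[C@@](C)(O[Si](CC)(CC)CC)CCC=C(C)C
F5 | step 11 | (3S,5S)-5,9-dimethyl-5-(triethylsilyloxy)dec-8-en-1-yn-3-ol | C#C[C@@H](O)C[C@@](C)(O[Si](CC)(CC)CC)CCC=C(C)C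
F6 | step 11 | (5S)-5-[(2S)-2,6-dimethyl-2-(triethylsilyloxy)hept-5-en-1-yl]-4-(propan-2-yl)-2,5-dihydro-1,2-oxamagnesole (magnesium chelate bridging the C5 oxygen and C3) | CC(C)C1=C[Mg]O[C@H]1C[C@@](C)(O[Si](CC)(CC)CC)CCC=C(C)C
F7 | step 11 | (1Z,3S,5S)-1-iodo-5,9-dimethyl-2-(propan-2-yl)-5-(triethylsilyloxy)deca-1,8-dien-3-ol | I/C=C(/C(C)C)[C@@H](O)C[C@@](C)(O[Si](CC)(CC)CC)CCC=C(C)C
F8 | step 11 | tert-butyl{[(1Z,3S,5S)-1-iodo-5,9-dimethyl-2-(propan-2-yl)-5-(triethylsilyloxy)deca-1,8-dien-3-yl]oxy}dimethylsilane | I/C=C(/C(C)C)[C@@H](O[Si](C)(C)C(C)(C)C)C[C@@](C)(O[Si](CC)(CC)CC)CCC=C(C)C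
F9 | step 11 | (6S,8S,9Z)-8-(tert-butyldimethylsilyloxy)-10-iodo-2,6-dimethyl-9-(propan-2-yl)-6-(triethylsilyloxy)dec-9-ene-2,3-diol, both C3 epimers | I/C=C(/C(C)C)[C@@H](O[Si](C)(C)C(C)(C)C)C[C@@](C)(O[Si](CC)(CC)CC)CCC(O)C(C)(C)O
F10 | step 11 | (4S,6S,7Z)-6-(tert-butyldimethylsilyloxy)-8-iodo-4-methyl-7-(propan-2-yl)-4-(triethylsilyloxy)oct-7-enal | I/C=C(/C(C)C)[C@@H](O[Si](C)(C)C(C)(C)C)C[C@@](C)(O[Si](CC)(CC)CC)CCC=O
F11 | step 11 | (4S,6S,7Z)-6-(tert-butyldimethylsilyloxy)-8-iodo-4-methyl-7-(propan-2-yl)-4-(triethylsilyloxy)oct-7-en-1-ol | I/C=C(/C(C)C)[C@@H](O[Si](C)(C)C(C)(C)C)C[C@@](C)(O[Si](CC)(CC)CC)CCCO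
F12 | step 11 | tert-butyl{[(1Z,3S,5S)-1,8-diiodo-5-methyl-2-(propan-2-yl)-5-(triethylsilyloxy)oct-1-en-3-yl]oxy}dimethylsilane | I/C=C(/C(C)C)[C@@H](O[Si](C)(C)C(C)(C)C)C[C@@](C)(O[Si](CC)(CC)CC)CCCI
F13 | step 11 | tert-butyl{[(1Z,3S,5S)-1-iodo-5-methyl-2-(propan-2-yl)-5-(triethylsilyloxy)dec-1-en-9-yn-3-yl]oxy}dimethylsilane | I/C=C(/C(C)C)[C@@H](O[Si](C)(C)C(C)(C)C)C[C@@](C)(O[Si](CC)(CC)CC)CCCC#C
F14 | step 11 | [(1E,6S,8S,9Z)-8-(tert-butyldimethylsilyloxy)-10-iodo-2,6-dimethyl-9-(propan-2-yl)-6-(triethylsilyloxy)deca-1,9-dien-1-yl]dimethylalumane | I/C=C(/C(C)C)[C@@H](O[Si](C)(C)C(C)(C)C)C[C@@](C)(O[Si](CC)(CC)CC)CCC/C(C)=C/[Al](C)C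
F15 | step 11 | tert-butyl{[(1Z,3S,5S,9E)-1-iodo-5,9-dimethyl-2-(propan-2-yl)-10-(4,4,5,5-tetramethyl-1,3,2-dioxaborolan-2-yl)-5-(triethylsilyloxy)deca-1,9-dien-3-yl]oxy}dimethylsilane | I/C=C(/C(C)C)[C@@H](O[Si](C)(C)C(C)(C)C)C[C@@](C)(O[Si](CC)(CC)CC)CCC/C(C)=C/B1OC(C)(C)C(C)(C)O1
F16 | step 11 | tert-butyl{[(1E,3Z,5S,7S)-4-isopropyl-1,7-dimethyl-7-(triethylsilyloxy)cyclodeca-1,3-dien-5-yl]oxy}dimethylsilane (target numbering) | C/C1=C\C=C(\C(C)C)[C@@H](O[Si](C)(C)C(C)(C)C)C[C@@](C)(O[Si](CC)(CC)CC)CCC1
F17 | step 9 | triethyl{[(1E,5S,9E)-1,10-diiodo-5,9-dimethyl-2-(propan-2-yl)deca-1,9-dien-5-yl]oxy}silane | I/C=C(/C(C)C)CC[C@@](C)(O[Si](CC)(CC)CC)CCC/C(C)=C/I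
F0 | step 8 | none | none
F18 | step 4 | dibromo[(1Z)-2-bromo-3-methylbut-1-en-1-yl]borane | CC(C)/C(Br)=C/B(Br)Br
F19 | step 4 | 2-[(1Z)-2-bromo-3-methylbut-1-en-1-yl]-4,4,5,5-tetramethyl-1,3,2-dioxaborolane | CC(C)/C(Br)=C/B1OC(C)(C)C(C)(C)O1
F20 | step 4 | bromo[(3S)-3,7-dimethyl-3-(triethylsilyloxy)oct-6-en-1-yl]zinc | Br[Zn]CC[C@@](C)(O[Si](CC)(CC)CC)CCC=C(C)C
F21 | step 4 | triethyl{[(1E,5S)-5,9-dimethyl-2-(propan-2-yl)-1-(4,4,5,5-tetramethyl-1,3,2-dioxaborolan-2-yl)deca-1,8-dien-5-yl]oxy}silane | B1(OC(C)(C)C(C)(C)O1)/C=C(/C(C)C)CC[C@@](C)(O[Si](CC)(CC)CC)CCC=C(C)C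
A1 | alternative 1 | (1E,3Z,5S)-4-isopropyl-5-(4-methoxybenzyloxy)-1-methylcyclodeca-1,3-dien-7-one (target numbering) | C/C1=C\C=C(\C(C)C)[C@@H](OCc2ccc(OC)cc2)CC(=O)CCC1
A2 | alternative 2 | (1E,3Z,5S,7S)-5-(tert-butyldimethylsilyloxy)-4-isopropyl-1,7-dimethylcyclodeca-1,3-dien-7-ol (target numbering) | C/C1=C\C=C(\C(C)C)[C@@H](O[Si](C)(C)C(C)(C)C)C[C@@](C)(O)CCC1
A3 | alternative 3 | (1E,3Z,7S)-4-isopropyl-1,7-dimethyl-7-(triethylsilyloxy)cyclodeca-1,3-dien-5-one (target numbering) | C/C1=C\C=C(\C(C)C)C(=O)C[C@@](C)(O[Si](CC)(CC)CC)CCC1
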